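## The problem

Atom labels follow the SMILES string: C1 (methyl), C2, C3 (acid), C4–C9 (ring A), C10 (lactone C=O), O11, C12, C13 (spiro centre), C14 (ketone), C15, C16, O17, C18, C19 and C20 (CMe2). Cyclohexane ring A is cis-fused along C7–C8 to δ-lactone ring B (C7, C8, C10, O11, C12, C13). Ring B is spiro-linked at C13 to cyclohexanone ring C (C13, C14, C15, C16, C20, C19), which the O17–C18 bridge turns into an 8,8-dimethyl-6-oxabicyclo[3.2.1]octan-3-one. The hardest point is quaternary C13: it carries C7, C12, C14 and C19, lies between the stereocentres C7 and C19, and is one atom from quaternary C20, so C13–C7 is the most hindered bond. Of the seven stereocentres, C16 is tied to C19 by the bridge, C12 is cis and C7 trans to C18 on ring C, H7 points into the crowded C19/C20 side, C7 and C8 are cis, the C4 side chain is trans to both, and exocyclic C2 cannot be controlled from the ring. Because H7 faces the hindered side, reducing an sp2 C7 after C13 is in place would add hydrogen from the open C14 side and give the wrong epimer; C7 must therefore arrive as a finished stereocentre, whereas C8 can be set last. Sensitive points are the β-alkoxy ketone C14–C15–C16–O17 (retro-oxa-Michael through a C15 enolate), the β-acyloxy ketone array C14–C13–C12–O11 (E1cB in any precursor enolised at C13), and the epimerisable centres C8 and C2. The enabling feature is the chain O17–C18–C19–C13–C14(=O) in ring C: C18 on C19 and C7 on C13 stand anti across C19–C13 and the next atom is a carbonyl carbon, which is the retron of a Prins cyclisation ended by a pinacol shift in a ring C cyclohexene (C13=C19) carrying O17–CH2(+) on C16 and C7 on a C14 carbinol.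

## Retrosynthesis

**28 to 27.**
- The cut removes the hydrogens at C8 and C9 and restores the benzyl ester, giving unsaturated spirolactone 27.
- C8 is the only ring stereocentre that can wait. In 27, H7 is axial to rings A and B and C14 is axial on ring B, so C14 covers the face of C8=C9 opposite to H7.
- The forward step needs syn addition of H2 from the H7 face (the cis fusion), together with hydrogenolysis.

**27 to 25.**
- The cut is the C10–O11 lactone bond, through hydroxy ester 26.
- Leaving ring B open keeps C12–O11 as a silyl ether rather than an acyloxy group that could take part in the cation chemistry of the key step.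
- Closure is a six-membered lactonisation of a primary alcohol onto a nearby ester.

**25 to 23 (key cut).**
- C18–C19 is cut and C7 is moved back from C13 to C14, through formal 24.
- The hindered C13–C7 bond is thus made first as C14–C7, at a flat carbonyl carbon, and only then shifted.
- Cutting C13–C7 directly calls for an enolate that eliminates O11. Cutting C13–C12 calls for attack on the wrong face.
- Precursor 23 has one ring less, no quaternary stereocentre and no bridge.
- The forward reaction must form two C–C bonds, two stereocentres and the ketone, with C7 keeping its configuration.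

**23 to 14 + 21.**
- The cut is C14–C7, and it gives two fragments of ten skeletal carbons each.
- An allylzinc 22 carrying its ester on C8 is chosen over a saturated cyclohexyl metal. It tolerates both esters, adds 1,2 to hindered ketones, and leaves C8=C9 as the handle for C8.
- Both allylic chloride isomers converge on 22.
- The addition must be anti to the C4 side chain (setting C7) and anti to C16–OMOM (setting C14).

**21 to 15.**
- C18 comes from MOMCl, so the protecting group becomes a ring atom.
- O17 comes from an enantioselective β-borylation of dienone 18 (through 19 to 20).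
- C12 comes from formaldehyde (16, protected as 17).
- The single stereocentre of 21 (C16) later controls C14, C13 and C19.

**14 to 10.**
- C10 is introduced by carbonylation of iodide 12 to give 13, which is then chlorinated.
- The iodide comes from enone 10 through 11.
- Reduction precedes carbonylation so that no 2-acyl enone, which could tautomerise through C4, is ever formed.

**10 to 1 + 2 + 8.**
- Ring A is cut at C4–C5 and C8=C9, a Robinson-type annulation of aldehyde 7 with enone 8 through 9.
- C4 is set by the amine catalyst next to a C2 that is already fixed.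
- C2 comes from an auxiliary-controlled allylation (1 + 2, through 3, to 4, then 5 and ozonide 6).
- The otherwise uncontrollable C2/C4 pair is thus set by two independent reagents.

## Roads not taken

Alternative 1: cut C7–C8 and C4–C9 (the most obvious route).
- The forward key step is an intramolecular Diels–Alder reaction of acrylate triene A1, which closes rings A and B together.
- A1 already contains C13, so the hardest centre would still have to be made by hydroxymethylation of a β-alkoxy ketone enolate.
- Suprafacial addition maps an E,E-diene onto cis substituents at C7 and C4. The trans relation of the target therefore demands the E,Z-diene drawn, which reaches the s-cis form poorly.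
- An extra alkene also remains to be removed.

Alternative 2: cut C13–C7 along the 1,5-dicarbonyl path C14–C13–C7–C8–C10.
- The forward key step is an intramolecular Michael addition of the C13 enolate of keto ester A2 onto C7=C8.
- That enolate has a carboxylate leaving group on C12 and should eliminate (E1cB) faster than it closes a 6-endo ring onto a weak, β-substituted acceptor.
- The same base can open the oxa-bridge through C15.
- The chosen plan never enolises C13.

Alternative 3: cut C13–C7 with C7 as an sp2 carbon.
- The forward sequence is palladium-catalysed α-alkenylation (or a shift of a cyclohexenyl group), lactonisation to the tetrasubstituted lactone A3, and hydrogenation of C7=C8.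
- The union is short, but hydrogen would have to reach C7 from the face covered by C19 and the syn methyl of C20, while the open face lies on the C14 side.
- The alkene is also tetrasubstituted and next to a quaternary carbon.
- The chosen plan brings H7 in with the migrating carbon.

Key step: step 15

Assumption: the sense of induction in steps 4 and 12 is taken from simple aldehydes and from cyclohex-2-enone; if either is opposite, the mirror-image catalyst or ligand is used.

## Route

Step 1
Reactants: 1 (4S)-4-benzyl-3-propanoyl-1,3-oxazolidin-2-one; 2 allyl iodide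
Product: 4 (4S)-4-benzyl-3-[(2R)-2-methylpent-4-enoyl]-1,3-oxazolidin-2-one, via sodium enolate 3 (not isolated)
Conditions: NaHMDS, THF, −78 °C; then 2, −78 to −40 °C
Reagents that add atoms: none
Why: Evans alkylation; the chelated Z-enolate is attacked on the face away from the benzyl group, which sets C2 as R.

Step 2
Reactants: 4
Product: 5 benzyl (2R)-2-methylpent-4-enoate
Conditions: BnOH, n-BuLi, THF, 0 °C
Reagents that add atoms: benzyl alcohol, OCc1ccccc1
Why: Transesterification with lithium benzyloxide at the exocyclic carbonyl; this is the standard non-epimerising removal of the auxiliary and it installs the ester that the last step cleaves.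

Step 3
Reactants: 5
Product: 7 benzyl (2R)-2-methyl-4-oxobutanoate, via ozonide 6 (not isolated)
Conditions: O3, CH2Cl2, −78 °C; then PPh3, −78 °C to rt
Reagents that add atoms: ozone, [O-][O+]=O
Why: Ozonolysis with reductive work-up; C2 is β to the new aldehyde and is not at risk.

Step 4
Reactants: 7; 8 but-3-en-2-one
Product: 10 benzyl (2R)-2-[(1R)-4-oxocyclohex-2-en-1-yl]propanoate, via keto aldehyde 9 (not isolated)
Conditions: (S)-α,α-diphenylprolinol trimethylsilyl ether (10 mol %), ethyl 3,4-dihydroxybenzoate (20 mol %), neat, 4 °C; then LiOH (0.3 equiv), i-PrOH, 0 °C to rt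
Reagents that add atoms: none
Why: Enamine-catalysed Michael addition followed by intramolecular aldol condensation (Robinson-type annulation). The diarylmethyl group of the catalyst shields one enamine face and sets C4. Hydroxide rather than a secondary amine closes the ring so that C4 is not re-enolised.

Step 5
Reactants: 10
Product: 11 benzyl (2R)-2-[(1S)-3-iodo-4-oxocyclohex-2-en-1-yl]propanoate
Conditions: I2, pyridine, CH2Cl2, 0 °C to rt
Reagents that add atoms: iodine, II
Why: α-Iodination of an enone by conjugate addition of pyridine, iodination of the enolate and elimination; C4–H is not touched.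

Step 6
Reactants: 11
Product: 12 benzyl (2R)-2-[(1S,4R)-4-hydroxy-3-iodocyclohex-2-en-1-yl]propanoate
Conditions: NaBH4, CeCl3·7H2O, MeOH, −78 °C
Reagents that add atoms: none
Why: Luche 1,2-reduction; axial hydride attack should give mainly the 1,4-trans alcohol, and this centre (C7) is erased at the zinc stage anyway.

Step 7
Reactants: 12
Product: 13 methyl (3R,6R)-3-[(2R)-1-(benzyloxy)-1-oxopropan-2-yl]-6-hydroxycyclohex-1-ene-1-carboxylate
Conditions: Pd(PPh3)4 (5 mol %), CO (1 atm), Et3N, MeOH/DMF, 50 °C
Reagents that add atoms: carbon monoxide, [C-]#[O+]; methanol, CO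
Why: Palladium-catalysed methoxycarbonylation of an alkenyl iodide installs C10; methanol as cosolvent outruns the neighbouring hydroxyl.

Step 8
Reactants: 13
Product: 14 methyl (3R,6S)-3-[(2R)-1-(benzyloxy)-1-oxopropan-2-yl]-6-chlorocyclohex-1-ene-1-carboxylate
Conditions: PPh3, CCl4, CH2Cl2, 0 °C to rt
Reagents that add atoms: tetrachloromethane, ClC(Cl)(Cl)Cl
Why: Appel reaction, drawn with inversion; any SN2′ isomer or C7 epimer is harmless because all of them give the same allylzinc.

Step 9
Reactants: 15 4,4-dimethylcyclohex-2-en-1-one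
Product: 16 2-(hydroxymethyl)-4,4-dimethylcyclohex-2-en-1-one
Conditions: aqueous formaldehyde, DMAP (20 mol %), THF/H2O, rt
Reagents that add atoms: formaldehyde, C=O
Why: Morita–Baylis–Hillman reaction of a cyclic enone with formaldehyde puts C12 on C13.

Step 10
Reactants: 16
Product: 17 2-{[(tert-butyldiphenylsilyl)oxy]methyl}-4,4-dimethylcyclohex-2-en-1-one
Conditions: TBDPSCl, imidazole, CH2Cl2, rt
Reagents that add atoms: tert-butyl(chloro)diphenylsilane, CC(C)(C)[Si](Cl)(c1ccccc1)c1ccccc1
Why: Standard silylation; the bulky, weakly donating and Lewis-acid-stable ether is chosen with step 15 in mind.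

Step 11
Reactants: 17
Product: 18 2-{[(tert-butyldiphenylsilyl)oxy]methyl}-4,4-dimethylcyclohexa-2,5-dien-1-one
Conditions: IBX (2.5 equiv), DMSO, 75 °C
Reagents that add atoms: none
Why: IBX dehydrogenation of a ketone; only the C15–C16 side carries removable hydrogens.

Step 12
Reactants: 18
Product: 20 (5R)-2-{[(tert-butyldiphenylsilyl)oxy]methyl}-5-hydroxy-4,4-dimethylcyclohex-2-en-1-one, via boryl ketone 19 (not isolated)
Conditions: CuCl (5 mol %), (R)-1-[(S)-2-(diphenylphosphino)ferrocenyl]ethyldicyclohexylphosphine (6 mol %), NaOt-Bu (10 mol %), B2pin2, MeOH, THF, −20 °C; then NaBO3·4H2O, THF/H2O, 0 °C to rt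
Reagents that add atoms: bis(pinacolato)diboron, CC1(C)OB(OC1(C)C)B1OC(C)(C)C(C)(C)O1 (boron group of 19); sodium perborate, [Na+].[Na+].O[B-]1(O)OO[B-](O)(O)OO1 (oxygen of 20)
Why: Copper-catalysed enantioselective conjugate borylation followed by stereoretentive oxidation. The α-substituted C13=C19 enone is the slower acceptor, so boron goes to C16, and the ligand sets C16.

Step 13
Reactants: 20
Product: 21 (5R)-2-{[(tert-butyldiphenylsilyl)oxy]methyl}-5-(methoxymethoxy)-4,4-dimethylcyclohex-2-en-1-one
Conditions: MOMCl, i-Pr2NEt, CH2Cl2, 0 °C to rt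
Reagents that add atoms: chloromethyl methyl ether, COCCl
Why: Standard acetal protection under a weak base that should not trigger β-elimination; its CH2 becomes C18.

Step 14
Reactants: 14; 21
Product: 23 methyl (3R,6R)-3-[(2R)-1-(benzyloxy)-1-oxopropan-2-yl]-6-[(1R,5R)-2-{[(tert-butyldiphenylsilyl)oxy]methyl}-1-hydroxy-5-(methoxymethoxy)-4,4-dimethylcyclohex-2-en-1-yl]cyclohex-1-ene-1-carboxylate, via allylzinc chloride 22 (not isolated)
Conditions: Zn dust, LiCl, THF, 25 °C; then 21, −78 °C; cold aqueous work-up
Reagents that add atoms: zinc, [Zn] (in 22 only)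
Why: LiCl-assisted zinc insertion and 1,2-addition of a cyclic, ester-bearing allylzinc to a ketone through a Zimmerman–Traxler chair. Zinc sits on C9 anti to the C4 side chain and delivers C14 to C7 on that same face (sets C7). The ketone is attacked anti to the axial C16–OMOM group (sets C14, with OH syn to O17).

Step 15
Reactants: 23
Product: 25 methyl (3R,6S)-3-[(2R)-1-(benzyloxy)-1-oxopropan-2-yl]-6-[(1R,2S,5R)-2-{[(tert-butyldiphenylsilyl)oxy]methyl}-8,8-dimethyl-3-oxo-6-oxabicyclo[3.2.1]octan-2-yl]cyclohex-1-ene-1-carboxylate, via bridged formal 24 (not isolated)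
Conditions: SnCl4 (2.0 equiv), 2,6-di-tert-butyl-4-methylpyridine (1.2 equiv), CH2Cl2, −78 to −30 °C
Reagents that add atoms: none
Why: Proposed new method: SnCl4 ionises the MOM acetal, the syn C14 hydroxyl traps the ion as bridged formal 24, and renewed opening of 24 at the hindered O14–C18 bond gives the oxocarbenium ion O17=C18H2(+) next to a stannate alkoxide on C14. C19 of the trisubstituted C13=C19 alkene attacks C18 (Markovnikov sense, tertiary cation at C13), which closes the tetrahydrofuran ring C16–O17–C18–C19–C20 in a 5-exo-trig mode with respect to the alkene and turns ring C into the 6-oxabicyclo[3.2.1]octane. The cation is quenched by the 1,2-shift of C7 from C14 to C13, pushed by the alkoxide, which releases the C14 ketone; this second event closes no ring. The closest known reaction types are the pinacol-terminated Prins cyclisation of allylic diol acetals and the (3,5)-oxonium-ene closure of tetrahydrofurans; what is new is the bridging topology and the shift of an exocyclic, stereogenic sec-alkyl group. C19 is set by the tether, since C18 hangs from axial O17 and reaches only the upper face; C13 is set by anti addition, since C7 sits on the lower face of C14 and moves suprafacially to the lower lobe at C13; C7 keeps its configuration because a migrating carbon moves with retention. The step needs the C7 shift to beat hydride shift from C12, ring contraction by C15, proton loss and ionisation at C14. In its favour, the stannate alkoxide is a far better donor than the bulky silyl ether on O12, the C14–C15 bond lies near the nodal plane of the cation in the flattened half-chair, and low temperature with a hindered base holds back ionisation. The C8=C9 alkene is deactivated by its ester and should stay out of the cation chemistry.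

Step 16
Reactants: 25
Product: 27 unsaturated spirolactone benzyl ester (ring B closed, C8=C9; C2 R, C4 R, C7 S, C13 S, C16 R, C19 R), via hydroxy ester 26 (not isolated)
Conditions: HF·pyridine, THF, 0 °C to rt; then camphorsulfonic acid (10 mol %), toluene, 60 °C
Reagents that add atoms: none
Why: Acidic fluoride desilylation followed by acid-catalysed lactonisation to a six-membered ring; base is avoided so that the oxa-bridge and C4–H (γ to the ester) stay intact.

Step 17
Reactants: 27
Product: 28 target acid CNP0152427.2 (C2 R, C4 R, C7 R, C8 S, C13 S, C16 R, C19 R)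
Conditions: H2 (1 atm), Pd/C (10 %), EtOAc, rt
Reagents that add atoms: none
Why: Heterogeneous hydrogenation with hydrogenolysis of the benzyl ester. Syn addition from the face of axial H7, opposite to axial C14 on ring B, sets C8 and gives the cis fusion. The isolated ketone and the ether bridge are inert.

## Compound list

1 | (4S)-4-benzyl-3-propanoyl-1,3-oxazolidin-2-one | CCC(=O)N1[C@@H](Cc2ccccc2)COC1=O | starting material
2 | allyl iodide (3-iodoprop-1-ene) | C=CCI | starting material
3 | sodium (Z)-enolate of 1 | C/C=C(\[O-])N1[C@@H](Cc2ccccc2)COC1=O.[Na+] | intermediate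
4 | (4S)-4-benzyl-3-[(2R)-2-methylpent-4-enoyl]-1,3-oxazolidin-2-one | C[C@@H](C(=O)N1[C@@H](Cc2ccccc2)COC1=O)CC=C | intermediate
5 | benzyl (2R)-2-methylpent-4-enoate | C[C@@H](C(=O)OCc1ccccc1)CC=C | intermediate
6 | benzyl (2R)-2-methyl-3-(1,2,4-trioxolan-3-yl)propanoate (ozonide) | C[C@@H](C(=O)OCc1ccccc1)CC1OCOO1 | intermediate
7 | benzyl (2R)-2-methyl-4-oxobutanoate | C[C@@H](C(=O)OCc1ccccc1)CC=O | intermediate
8 | but-3-en-2-one | C=CC(C)=O | starting material
9 | benzyl (2R,3S)-3-formyl-2-methyl-6-oxoheptanoate | C[C@@H](C(=O)OCc1ccccc1)[C@@H](C=O)CCC(C)=O | intermediate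
10 | benzyl (2R)-2-[(1R)-4-oxocyclohex-2-en-1-yl]propanoate | C[C@@H](C(=O)OCc1ccccc1)[C@@H]1CCC(=O)C=C1 | intermediate
11 | benzyl (2R)-2-[(1S)-3-iodo-4-oxocyclohex-2-en-1-yl]propanoate | C[C@@H](C(=O)OCc1ccccc1)[C@@H]1CCC(=O)C(I)=C1 | intermediate
12 | benzyl (2R)-2-[(1S,4R)-4-hydroxy-3-iodocyclohex-2-en-1-yl]propanoate | C[C@@H](C(=O)OCc1ccccc1)[C@@H]1CC[C@@H](O)C(I)=C1 | intermediate
13 | methyl (3R,6R)-3-[(2R)-1-(benzyloxy)-1-oxopropan-2-yl]-6-hydroxycyclohex-1-ene-1-carboxylate | C[C@@H](C(=O)OCc1ccccc1)[C@@H]1CC[C@@H](O)C(C(=O)OC)=C1 | intermediate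
14 | methyl (3R,6S)-3-[(2R)-1-(benzyloxy)-1-oxopropan-2-yl]-6-chlorocyclohex-1-ene-1-carboxylate | C[C@@H](C(=O)OCc1ccccc1)[C@@H]1CC[C@H](Cl)C(C(=O)OC)=C1 | intermediate
15 | 4,4-dimethylcyclohex-2-en-1-one | CC1(C)CCC(=O)C=C1 | starting material
16 | 2-(hydroxymethyl)-4,4-dimethylcyclohex-2-en-1-one | CC1(C)CCC(=O)C(CO)=C1 | intermediate
17 | 2-{[(tert-butyldiphenylsilyl)oxy]methyl}-4,4-dimethylcyclohex-2-en-1-one | CC1(C)CCC(=O)C(CO[Si](c2ccccc2)(c3ccccc3)C(C)(C)C)=C1 | intermediate
18 | 2-{[(tert-butyldiphenylsilyl)oxy]methyl}-4,4-dimethylcyclohexa-2,5-dien-1-one | CC1(C)C=CC(=O)C(CO[Si](c2ccccc2)(c3ccccc3)C(C)(C)C)=C1 | intermediate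
19 | (5R)-2-{[(tert-butyldiphenylsilyl)oxy]methyl}-4,4-dimethyl-5-(4,4,5,5-tetramethyl-1,3,2-dioxaborolan-2-yl)cyclohex-2-en-1-one | O=C1C[C@@H](B2OC(C)(C)C(C)(C)O2)C(C)(C)C=C1CO[Si](c3ccccc3)(c4ccccc4)C(C)(C)C | intermediate
20 | (5R)-2-{[(tert-butyldiphenylsilyl)oxy]methyl}-5-hydroxy-4,4-dimethylcyclohex-2-en-1-one | O=C1C[C@@H](O)C(C)(C)C=C1CO[Si](c3ccccc3)(c4ccccc4)C(C)(C)C | intermediate
21 | (5R)-2-{[(tert-butyldiphenylsilyl)oxy]methyl}-5-(methoxymethoxy)-4,4-dimethylcyclohex-2-en-1-one | O=C1C[C@@H](OCOC)C(C)(C)C=C1CO[Si](c3ccccc3)(c4ccccc4)C(C)(C)C | intermediate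
22 | allylzinc chloride of ring A (drawn with zinc on C9, trans to the C4 side chain; fluxional) | C[C@@H](C(=O)OCc1ccccc1)[C@@H]1CCC=C(C(=O)OC)[C@H]1[Zn]Cl | intermediate
23 | tertiary alcohol of step 14 (C14–OH cis to C16–OMOM on ring C; C7–C14 bond trans to the C4 side chain on ring A) | C[C@@H](C(=O)OCc3ccccc3)[C@@H]1CC[C@H](C(C(=O)OC)=C1)[C@]4(O)C[C@@H](OCOC)C(C)(C)C=C4CO[Si](c5ccccc5)(c6ccccc6)C(C)(C)C | intermediate
24 | bridged formal (2,4-dioxabicyclo[3.3.1]non-6-ene; O14–C18H2–O17 spans C14 and C16) | C[C@@H](C(=O)OCc3ccccc3)[C@@H]1CC[C@H](C(C(=O)OC)=C1)[C@]42C[C@@H](OCO2)C(C)(C)C=C4CO[Si](c5ccccc5)(c6ccccc6)C(C)(C)C | intermediate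
25 | oxa-bridged ketone of step 15 (C13 quaternary; C12 cis and C7 trans to C18) | C[C@@H](C(=O)OCc3ccccc3)[C@@H]1CC[C@H](C(C(=O)OC)=C1)[C@]4(CO[Si](c5ccccc5)(c6ccccc6)C(C)(C)C)C(=O)C[C@H]2OC[C@@H]4C2(C)C | intermediate
26 | hydroxy ester (25 with free C12–OH) | C[C@@H](C(=O)OCc3ccccc3)[C@@H]1CC[C@H](C(C(=O)OC)=C1)[C@]4(CO)C(=O)C[C@H]2OC[C@@H]4C2(C)C | intermediate
27 | unsaturated spirolactone benzyl ester (C8=C9) | C[C@@H](C(=O)OCc3ccccc3)[C@@H]1CC[C@@H]2C(=C1)C(=O)OC[C@]21C(=O)C[C@H]2OC[C@@H]1C2(C)C | intermediate
28 | CNP0152427.2 | C[C@@H](C(=O)O)[C@@H]1CC[C@@H]2[C@H](C1)C(=O)OC[C@]21C(=O)C[C@H]2OC[C@@H]1C2(C)C | target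

## Step count and least certain steps

Total: 17 steps. Longest linear sequence: 12 steps (steps 1–8, then 14–17). Ring C fragment 21 takes 5 steps (steps 9–13).

**Step 15 (key step, new method).**
- Risks:
  - A 1,2-hydride shift from C12 could quench the C13 cation, because the C12–H bonds can always align with it.
  - The tertiary allylic C14–O bond could ionise.
  - Opening of the formal the other way round could lead to a 2-oxonia-Cope allyl transfer that breaks C14–C7.
  - If the cation relaxes to a full chair, ring contraction through C15 becomes possible.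
- Fallback (known chemistry), from 15 and 13 back to 25:
  - 15 is dehydrogenated with IBX to 4,4-dimethylcyclohexa-2,5-dien-1-one F1.
  - Copper-catalysed asymmetric conjugate addition of (dimethylphenylsilyl)methylmagnesium chloride, with capture of the enolate by formaldehyde, gives trans hydroxymethyl enone F2, which is silylated to TBDPS ether F3.
  - The cross-conjugated lithium enolate of F3 can form only at C13. It is allylated under Tsuji–Trost conditions with methyl carbonate F4 (made from 13), anti to the C18 arm, to give quaternary enone F5.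
  - Fleming–Tamao oxidation (KBr, AcOOH) frees primary alcohol F6, which closes by oxa-Michael addition onto C16 to give 25.

**Step 14.**
- Risks:
  - Facial selectivity at C14 may be poor if zinc is chelated by the MOM oxygens.
  - Control at C7 may erode because the allylzinc is fluxional.
  - The new bond may form at C9 instead of C7.
  - The zinc alkoxide may lactonise onto C10 on warming.
- Fallback, from 14 back to 23:
  - Copper-catalysed γ-selective (anti SN2′) borylation of 14 with B2pin2 gives allylboronate F7, with boron fixed on C9 trans to the side chain.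
  - KHF2 converts F7 into potassium trifluoroborate F8.
  - F8 is configurationally stable and adds to 21 on montmorillonite K10 through a closed transition state. C7 is then set by stereospecific transfer rather than by a pre-equilibrium.

**Step 12.**
- Risks: enantioselectivity may be low at a β-carbon next to CMe2, conversion may be slow, and the β-hydroxy ketone may lose water back to 18.
- Fallback, from 18 back to 20:
  - Primary-amine-salt-catalysed asymmetric epoxidation (H2O2) of the less substituted enone gives epoxy ketone F9.
  - Reductive opening of F9 at C15 with (PhSe)2/NaBH4 gives 20.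

**Step 4.**
- Risks: the catalyst may be mismatched with the resident C2 centre, the aldehyde may self-condense, and C4 may epimerise during the basic ring closure.
- Fallback, from 10 (as a C4 mixture) back to 10:
  - Conjugate reduction with [(Ph3P)CuH]6 gives ketone F10, in which C4 is no longer stereogenic.
  - Desymmetrising deprotonation with lithium (S,S)-bis(1-phenylethyl)amide in the presence of TMSCl gives silyl enol ether F11.
  - Saegusa–Ito oxidation of F11 with Pd(OAc)2 returns 10 as one C4 epimer.

**Step 17.**
- Risks: the alkene may migrate to C7=C8 on the palladium surface, which would erase C7; uptake at the hindered trisubstituted alkene may be slow; hydrogen may attack from the C14 face.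
- Fallback, from 27 back to 28:
  - Conjugate hydride delivery to C9 with [(Ph3P)CuH]6, then protonation of the enolate at C8 from the open face, gives saturated benzyl ester F12.
  - F12 is then hydrogenolysed (H2, Pd/C) to 28.

## Further compounds

F1 | step 15 | 4,4-dimethylcyclohexa-2,5-dien-1-one | CC1(C)C=CC(=O)C=C1
F2 | step 15 | trans-5-{[dimethyl(phenyl)silyl]methyl}-6-(hydroxymethyl)-4,4-dimethylcyclohex-2-en-1-one | O=C1C=CC(C)(C)[C@@H](C[Si](C)(C)c2ccccc2)[C@@H]1CO
F3 | step 15 | TBDPS ether of F2 | O=C1C=CC(C)(C)[C@@H](C[Si](C)(C)c2ccccc2)[C@@H]1CO[Si](c3ccccc3)(c4ccccc4)C(C)(C)C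
F4 | step 15 | methyl carbonate of 13 | C[C@@H](C(=O)OCc1ccccc1)[C@@H]1CC[C@@H](OC(=O)OC)C(C(=O)OC)=C1
F5 | step 15 | C13-allylated enone (C7 trans to the C18 arm) | C[C@@H](C(=O)OCc3ccccc3)[C@@H]1CC[C@H](C(C(=O)OC)=C1)[C@]4(CO[Si](c5ccccc5)(c6ccccc6)C(C)(C)C)C(=O)C=CC(C)(C)[C@H]4C[Si](C)(C)c7ccccc7
F6 | step 15 | C18 primary alcohol of F5 | C[C@@H](C(=O)OCc3ccccc3)[C@@H]1CC[C@H](C(C(=O)OC)=C1)[C@]4(CO[Si](c5ccccc5)(c6ccccc6)C(C)(C)C)C(=O)C=CC(C)(C)[C@H]4CO
F7 | step 14 | ring A allylboronic acid pinacol ester (boron on C9) | C[C@@H](C(=O)OCc1ccccc1)[C@@H]1CCC=C(C(=O)OC)[C@H]1B2OC(C)(C)C(C)(C)O2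
F8 | step 14 | potassium allyltrifluoroborate from F7 | C[C@@H](C(=O)OCc1ccccc1)[C@@H]1CCC=C(C(=O)OC)[C@H]1[B-](F)(F)F.[K+]
F9 | step 12 | 5,6-epoxide of 18 (oxygen on the O17 face) | O=C1[C@H]2O[C@H]2C(C)(C)C=C1CO[Si](c3ccccc3)(c4ccccc4)C(C)(C)C
F10 | step 4 | benzyl (2R)-2-(4-oxocyclohexyl)propanoate | C[C@@H](C(=O)OCc1ccccc1)C1CCC(=O)CC1
F11 | step 4 | benzyl (2R)-2-[(1R)-4-(trimethylsilyloxy)cyclohex-3-en-1-yl]propanoate | C[C@@H](C(=O)OCc1ccccc1)[C@@H]1CCC(O[Si](C)(C)C)=CC1
F12 | step 17 | benzyl ester of 28 | C[C@@H](C(=O)OCc3ccccc3)[C@@H]1CC[C@@H]2[C@H](C1)C(=O)OC[C@]21C(=O)C[C@H]2OC[C@@H]1C2(C)C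
A1 | alternative 1 | acrylate of the C13 hydroxymethyl ketone carrying the E,Z-dienyl side chain | C[C@@H](C(=O)OCc1ccccc1)/C=C\C=C\[C@]1(COC(=O)C=C)C(=O)C[C@H]2OC[C@@H]1C2(C)C
A2 | alternative 2 | ring A cyclohex-1-enecarboxylate of the 2-(hydroxymethyl) bicyclic ketone | C[C@@H](C(=O)OCc1ccccc1)[C@@H]1CCC=C(C1)C(=O)OCC1C(=O)C[C@H]2OC[C@@H]1C2(C)C
A3 | alternative 3 | tetrasubstituted C7=C8 unsaturated spirolactone | C[C@@H](C(=O)OCc1ccccc1)[C@@H]1CCC2=C(C1)C(=O)OC[C@]21C(=O)C[C@H]2OC[C@@H]1C2(C)C
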